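## The problem

The target, (3R)-2,2-dimethyl-8-(3-methylbut-2-en-1-yl)-5-[(E)-2-phenylethenyl]-3,4-dihydro-2H-chromene-3,7-diol (15), is a prenylated pinosylvin whose resorcinol ring is pentasubstituted, with hydrogen only at C6. The dihydropyran is fused across C4a–C8a, so its C4 methylene lies peri to the styryl-bearing C5. The carbon between the two ring oxygens (C8) carries the prenyl group, and the C7 oxygen must end as a free phenol. The single stereocentre is C3 (R), a secondary carbinol between the quaternary C2 and the benzylic C4. No second stereocentre exists to relay its configuration, so it has to be set by a catalyst, and C4 must finish without oxygen. Along any route the molecule holds several alkenes of different character (the trisubstituted prenyl alkene, the E-stilbene and any chromene alkene used on the way), and all of them compete for oxidants. An o-prenylphenol closes to a second chroman under strong acid, the stilbene isomerises under light and acid, and any oxirane or leaving group at C4 is benzylic, ortho to O1 and para to O7, and so is liable to ionise. The enabling feature is that O1, C2(CH3)2, C3, C4 and the arene form a 2,2-dimethyl-2H-chromene when C3=C4 is a double bond. This cis, aryl-conjugated alkene is an excellent substrate for chiral Mn(salen) oxygen transfer, and in the derived oxirane only the C4–O bond is benzylic, so hydride can remove the C4 oxygen and leave C3–O and its configuration untouched.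

## Retrosynthesis

The first cut is the Cα=Cβ bond of the styryl group, giving aldehyde 13 and diethyl benzylphosphonate 14. The neighbouring cut at the aryl–vinyl bond C5–Cα would need a halide or triflate on C5. That would remove the carbonyl-level group at C5 which serves as an electron sink during the oxidation. Forming the stilbene last also means no oxidant ever meets it. Compound 13 is simpler by the benzylidene unit and its photolability. The forward olefination has to be E-selective and has to tolerate an unprotected phenol and secondary alcohol.

Aldehyde 13 is traced to triol 12 by adjustment of the benzylic oxidation level, and 12 to oxirane 11 by replacing the C4–H bond with the C4–O bond. One hydride operation on 11 is asked to open the oxirane at C4, reduce the C5 methyl ester and cleave the aryl pivalate. Halting the ester at the aldehyde stage beside an epoxide is not controllable, so over-reduction and selective re-oxidation are accepted at the cost of one step. The forward reaction must deliver hydride to benzylic C4 and not to neopentylic C3. Since the C3–O bond is never broken, the configuration of 11 passes unchanged into 12.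

The key disconnection removes both C–O bonds of the oxirane in 11 and returns the achiral, planar chromene 10. Other ways of oxygenating C3 compare poorly: dihydroxylation of C3=C4 leaves a surplus hydroxyl at C4 and would favour the prenyl alkene, dioxirane-based asymmetric epoxidation also favours the trisubstituted prenyl alkene, and reduction of a chroman-3-one needs extra steps to reach the ketone. Mn(salen) oxo transfer is the one oxidation whose intrinsic preference (cis, conjugated alkenes over isolated trisubstituted ones) matches the substrate. The forward step needs catalyst-controlled face selectivity, discrimination between the two alkenes of 10, and an oxirane that survives isolation. The last requirement is why O7 is carried as a pivalate and C5 as an ester.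

Pivalate 10 comes from phenol 9 by acylation, and the pyran ring of 9 is cut at O1–C2 and C4–C4a, a formal [3+3] union of resorcylate 6 with 3-methylbut-2-enal 7. In 6 the carbon between the hydroxyls is blocked by the prenyl group and the two remaining ring CH positions are equivalent by symmetry, so only one chromene constitution can form. Compound 6 has no heterocycle; the forward reaction only has to stop after one annulation.

Resorcylate 6 is unmasked from bis(methoxymethyl) ether 5, and the aryl–CH2 bond of 5 is cut to aryl bromide 2 and the prenyl organometallic 4, made from prenyl bromide 3. Electrophilic prenylation of a resorcylate would give mixtures of C2, C4 and O products, whereas the bromine of commercial 1 already marks the correct carbon. The ether groups of 2 only remove the acidic protons for the organozinc coupling. The forward coupling must give the linear, not the reverse-prenyl, isomer and must spare the ester.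

## Roads not taken

Alternative 1: The benzene ring itself is disconnected (C7–C8, C4a–C8a and C6–C7) into 3-[(E)-2-phenylethenyl]cyclobut-2-en-1-one A1 and the prenyl-substituted silyl ynol ether A2. The forward step is a Danheiser benzannulation: thermal ring opening of A1 to a vinylketene, [2+2] addition to A2, a second ring opening and 6π closure, giving the mono-silylated resorcinol A3.
- Merits: A3 is assembled convergently with prenyl and styryl in place. Its two oxygens are already differentiated, and the free hydroxyl is the one that must become O1. The chosen plan reaches this differentiation only through a stoichiometry-controlled mono-annulation of a symmetric diol, and here this road is better.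
- Weak points: A3 contains neither the pyran ring nor the stereocentre. Any later chromene epoxidation would have to select one alkene out of three, with the electron-rich stilbene present and a silyloxy group para to the benzylic oxirane carbon. A1 and A2 also each need several steps, and A2 is a hydrolytically fragile skipped enyne.
- Comparison: the chosen plan is longer on paper and spends three steps after the oxidation on redox and olefination. In return, its oxygen transfer is run on 10, which has only two alkenes and an electron-poor arene.

Alternative 2: The benzene ring is cut at C5–C6 and C4a–C8a and the pyranone at O1–C2, leading to the 2-prenyl-1-methoxy-1,3-bis(silyloxy)diene A4 and the styryl ynone A5. The forward step is a Diels–Alder addition, aromatisation by loss of methanol, and oxa-Michael closure of the new C8a phenol onto the dimethyl enone, giving chromanone A6.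
- Merits: both rings and every carbon substituent arise in one operation, with regiochemistry dictated by the polarised partners. No protecting groups or aryl coupling are needed. In convergence and ring construction this road is better than the chosen plan.
- Weak points: the oxygen of A6 is on C4, whereas 15 needs oxygen on C3 and a methylene at C4. The transposition needs either an enantioselective α-hydroxylation next to the quaternary C2 followed by benzylic deoxygenation beside a stilbene, or reduction and dehydration to a chromene that then faces the three-alkene problem. A C3 stereocentre α to the ketone would also be epimerisable, and the aryl ketone can reopen by retro-oxa-Michael reaction under base.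
- Comparison: the chosen plan places the oxygen on the correct carbon at the correct oxidation level in the stereodefining step itself.

Alternative 3: The cuts are C4–C4a and C5–Cα. The aryl iodide A7 carries the (R)-epoxide on a tertiary ether tether and is treated with Pd(0), norbornene A8 and styrene A9. The aryl–norbornyl palladacycle at C4a should open the tethered epoxide at its CH2 terminus and close the pyran ring; extrusion of A8 and Heck coupling with A9 then give the O7-methoxymethyl ether A10.
- Merits: if it worked, one step would form the heterocycle and the stilbene and leave a single deprotection. The stereocentre would be bought early on a small fragment. In step count after the key step and in independence from late asymmetric catalysis this road is clearly better.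
- Weak points: intramolecular epoxide alkylation through a palladacycle to form a six-membered ring is not an established mode. A7 has two unsubstituted positions ortho to iodine, the classic source of over-functionalisation in Catellani chemistry. The palladium alkoxide formed at C3 can undergo β-hydride elimination and destroy the stereocentre. A7 itself needs a tertiary alkyl aryl ether next to an enantioenriched epoxide on a hindered o-prenylphenol, and oxidative routes to that epoxide collide with the prenyl alkene.
- Comparison: against this brevity the chosen plan offers only close precedent for each step on the same functional-group pattern.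

Key step: step 6

Assumption: the configuration is read from the SMILES as 3R (ranking OH > C2 > C4 > H), and the commercial methyl ester 1 is used in place of the free 4-bromo-3,5-dihydroxybenzoic acid.

## Route

Step 1
Reactants: 1 methyl 4-bromo-3,5-dihydroxybenzoate
Product: 2 methyl 4-bromo-3,5-bis(methoxymethoxy)benzoate
Conditions: MOMCl (3 equiv), i-Pr2NEt (4 equiv), CH2Cl2, 0 °C to rt
Reagents that add atoms: chloromethyl methyl ether, COCCl
Why: Williamson-type O-alkylation of both phenols; the acetal ethers remove the acidic protons that would quench the organozinc of step 2 and are inert to zinc reagents and Pd(0).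

Step 2
Reactants: 2 methyl 4-bromo-3,5-bis(methoxymethoxy)benzoate; 3 1-bromo-3-methylbut-2-ene
Product: 5 methyl 3,5-bis(methoxymethoxy)-4-(3-methylbut-2-en-1-yl)benzoate, via (3-methylbut-2-en-1-yl)zinc bromide 4 (not isolated)
Conditions: Zn dust, LiCl, THF, 0 °C (slow addition of 3); then 2, Pd(OAc)2 (2 mol %), CPhos (4 mol %), THF, rt
Reagents that add atoms: none
Why: Negishi coupling of an allylic zinc halide with an aryl bromide; with a bulky biarylphosphine, reductive elimination takes place from the primary terminus of the allyl–palladium, and the 2,6-dialkoxyaryl group adds to this bias, so the linear prenyl arene should form. The organozinc does not attack the methyl ester at room temperature.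

Step 3
Reactants: 5 methyl 3,5-bis(methoxymethoxy)-4-(3-methylbut-2-en-1-yl)benzoate
Product: 6 methyl 3,5-dihydroxy-4-(3-methylbut-2-en-1-yl)benzoate
Conditions: p-TsOH·H2O (0.2 equiv), MeOH, 40 °C
Reagents that add atoms: none
Why: Acid-catalysed transacetalisation of the aryl methoxymethyl ethers to methanol; the mild acid and low temperature should leave the prenyl alkene unhydrated and the o-prenylphenol uncyclised.

Step 4
Reactants: 6 methyl 3,5-dihydroxy-4-(3-methylbut-2-en-1-yl)benzoate; 7 3-methylbut-2-enal
Product: 9 methyl 7-hydroxy-2,2-dimethyl-8-(3-methylbut-2-en-1-yl)-2H-chromene-5-carboxylate, via ortho-quinone methide dienone 8 (not isolated)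
Conditions: 7 (1.05 equiv), ethylenediammonium diacetate (20 mol %), xylene, 130 °C
Reagents that add atoms: none
Why: Formal [3+3] chromene annulation of a resorcinol with an enal: iminium-activated Knoevenagel-type C-alkylation ortho to one hydroxyl and para to the other, dehydration to 8 and oxa-6π electrocyclisation. The carbon between the hydroxyls is blocked and the two open carbons are symmetry-equivalent, so one constitution results; a near-stoichiometric amount of 7 limits a second annulation.

Step 5
Reactants: 9 methyl 7-hydroxy-2,2-dimethyl-8-(3-methylbut-2-en-1-yl)-2H-chromene-5-carboxylate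
Product: 10 methyl 7-[(2,2-dimethylpropanoyl)oxy]-2,2-dimethyl-8-(3-methylbut-2-en-1-yl)-2H-chromene-5-carboxylate
Conditions: PivCl (1.3 equiv), Et3N (2 equiv), DMAP (5 mol %), CH2Cl2, 0 °C to rt
Reagents that add atoms: pivaloyl chloride, CC(C)(C)C(=O)Cl
Why: DMAP-catalysed O-acylation of the remaining phenol; the acyl group turns the para oxygen from a strong into a weak donor towards C4 and is bulky enough to resist the basic aqueous oxidant of step 6.

Step 6
Reactants: 10 methyl 7-[(2,2-dimethylpropanoyl)oxy]-2,2-dimethyl-8-(3-methylbut-2-en-1-yl)-2H-chromene-5-carboxylate
Product: 11 methyl (1aR,7bR)-5-[(2,2-dimethylpropanoyl)oxy]-2,2-dimethyl-4-(3-methylbut-2-en-1-yl)-1a,7b-dihydro-2H-oxireno[2,3-c]chromene-7-carboxylate, i.e. the (3R,4R)-3,4-epoxide of 10 in chromane numbering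
Conditions: (R,R)-N,N'-bis(3,5-di-tert-butylsalicylidene)-1,2-cyclohexanediaminomanganese(III) chloride (5 mol %), 4-phenylpyridine N-oxide (20 mol %), aq NaOCl buffered to pH 11.3 (1.5 equiv), CH2Cl2, 0 °C
Reagents that add atoms: sodium hypochlorite, [Na+].[O-]Cl
Why: Jacobsen–Katsuki epoxidation: hypochlorite oxidises the Mn(III) salen complex to an oxo-Mn(V) species, stabilised by the N-oxide as axial ligand, and the cis, aryl-conjugated C3=C4 bond approaches the oxo group side-on. Oxygen is transferred stepwise, first to C3 to give a benzylic C4 radical and then by collapse of that radical onto the same oxygen, so the oxirane closes as a formal [2+1] atom transfer (3-exo radical rebound) on one face, and the six-membered ring forbids any cis/trans leakage. The closest known reaction is the epoxidation of 2,2-dimethyl-2H-chromenes bearing electron-withdrawing aryl substituents under these conditions, one of the most selective substrate classes for this catalyst. Both new stereocentres are catalyst-controlled: the (R,R)-diamine backbone and the tert-butyl groups leave one trajectory open, the C2 gem-dimethyl group steers the arene away from the ligand bulk, and the (R,R)-catalyst is expected to give the (3R,4R)-oxide, with C4 following C3 because the fusion must be cis. Chemoselectivity over the prenyl alkene is required and should follow from the mechanism, since the isolated trisubstituted alkene cannot stabilise the radical intermediate and is a slow substrate, and at pH 11.3 little free hypochlorous acid is available for ene-type chlorination. The oxirane must also survive: the pivalate para and the ester ortho to C4a destabilise a C4 cation, and the buffered basic medium excludes acid.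

Step 7
Reactants: 11 methyl (1aR,7bR)-5-[(2,2-dimethylpropanoyl)oxy]-2,2-dimethyl-4-(3-methylbut-2-en-1-yl)-1a,7b-dihydro-2H-oxireno[2,3-c]chromene-7-carboxylate
Product: 12 (3R)-5-(hydroxymethyl)-2,2-dimethyl-8-(3-methylbut-2-en-1-yl)-3,4-dihydro-2H-chromene-3,7-diol
Conditions: 11 added to LiAlH4 (4 equiv), THF, 0 °C to rt; Rochelle salt work-up
Reagents that add atoms: none
Why: Hydride opening of the benzylic epoxide at C4 (benzylic, and far less hindered than neopentylic C3), together with reduction of the methyl ester to the benzylic alcohol and reductive cleavage of the aryl pivalate. The C3–O bond is never broken, so C3 keeps its configuration and stays R because the ranking O > C2 > C4 > H is unchanged.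

Step 8
Reactants: 12 (3R)-5-(hydroxymethyl)-2,2-dimethyl-8-(3-methylbut-2-en-1-yl)-3,4-dihydro-2H-chromene-3,7-diol
Product: 13 (3R)-3,7-dihydroxy-2,2-dimethyl-8-(3-methylbut-2-en-1-yl)-3,4-dihydro-2H-chromene-5-carbaldehyde
Conditions: activated MnO2 (15 equiv), acetone, rt
Reagents that add atoms: none
Why: Heterogeneous MnO2 oxidation is selective for benzylic alcohols; the unactivated secondary C3 carbinol is not touched and the aldehyde is not oxidised further.

Step 9
Reactants: 13 (3R)-3,7-dihydroxy-2,2-dimethyl-8-(3-methylbut-2-en-1-yl)-3,4-dihydro-2H-chromene-5-carbaldehyde; 14 diethyl benzylphosphonate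
Product: 15 (3R)-2,2-dimethyl-8-(3-methylbut-2-en-1-yl)-5-[(E)-2-phenylethenyl]-3,4-dihydro-2H-chromene-3,7-diol
Conditions: 14 (1.5 equiv), KOt-Bu (4 equiv), THF/DMF, 0 °C to rt, exclusion of light; aq NH4Cl
Reagents that add atoms: none
Why: Horner–Wadsworth–Emmons olefination with a semi-stabilised benzylphosphonate carbanion; reversible addition and elimination of diethyl phosphate through the less hindered oxaphosphetane should give the E-stilbene. Excess base covers the phenol and the carbinol, and the phenoxide is meta to the formyl group and so does not deactivate it by conjugation.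

## Compound list

1 | methyl 4-bromo-3,5-dihydroxybenzoate | COC(=O)c1cc(O)c(Br)c(O)c1 | starting material
2 | methyl 4-bromo-3,5-bis(methoxymethoxy)benzoate | COCOc1cc(C(=O)OC)cc(OCOC)c1Br | intermediate
3 | 1-bromo-3-methylbut-2-ene (prenyl bromide) | CC(C)=CCBr | starting material
4 | (3-methylbut-2-en-1-yl)zinc bromide | CC(C)=CC[Zn]Br | intermediate (not isolated)
5 | methyl 3,5-bis(methoxymethoxy)-4-(3-methylbut-2-en-1-yl)benzoate | COCOc1cc(C(=O)OC)cc(OCOC)c1CC=C(C)C | intermediate
6 | methyl 3,5-dihydroxy-4-(3-methylbut-2-en-1-yl)benzoate | COC(=O)c1cc(O)c(CC=C(C)C)c(O)c1 | intermediate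
7 | 3-methylbut-2-enal | CC(C)=CC=O | starting material
8 | methyl 3-hydroxy-4-(3-methylbut-2-en-1-yl)-6-(3-methylbut-2-en-1-ylidene)-5-oxocyclohexa-1,3-diene-1-carboxylate (ortho-quinone methide dienone) | COC(=O)C1=CC(O)=C(CC=C(C)C)C(=O)C1=CC=C(C)C | intermediate (not isolated)
9 | methyl 7-hydroxy-2,2-dimethyl-8-(3-methylbut-2-en-1-yl)-2H-chromene-5-carboxylate | CC(C)=CCc1c(O)cc(C(=O)OC)c2c1OC(C)(C)C=C2 | intermediate
10 | methyl 7-[(2,2-dimethylpropanoyl)oxy]-2,2-dimethyl-8-(3-methylbut-2-en-1-yl)-2H-chromene-5-carboxylate | CC(C)=CCc1c(OC(=O)C(C)(C)C)cc(C(=O)OC)c2c1OC(C)(C)C=C2 | intermediate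
11 | methyl (1aR,7bR)-5-[(2,2-dimethylpropanoyl)oxy]-2,2-dimethyl-4-(3-methylbut-2-en-1-yl)-1a,7b-dihydro-2H-oxireno[2,3-c]chromene-7-carboxylate [(3R,4R)-epoxide of 10] | CC(C)=CCc1c(OC(=O)C(C)(C)C)cc(C(=O)OC)c2c1OC(C)(C)[C@@H]1O[C@@H]12 | intermediate
12 | (3R)-5-(hydroxymethyl)-2,2-dimethyl-8-(3-methylbut-2-en-1-yl)-3,4-dihydro-2H-chromene-3,7-diol | CC(C)=CCc1c(O)cc(CO)c2c1OC(C)(C)[C@H](O)C2 | intermediate
13 | (3R)-3,7-dihydroxy-2,2-dimethyl-8-(3-methylbut-2-en-1-yl)-3,4-dihydro-2H-chromene-5-carbaldehyde | CC(C)=CCc1c(O)cc(C=O)c2c1OC(C)(C)[C@H](O)C2 | intermediate
14 | diethyl benzylphosphonate | CCOP(=O)(Cc1ccccc1)OCC | starting material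
15 | (3R)-2,2-dimethyl-8-(3-methylbut-2-en-1-yl)-5-[(E)-2-phenylethenyl]-3,4-dihydro-2H-chromene-3,7-diol | CC(C)=CCc1c(O)cc(/C=C/c2ccccc2)c2c1OC(C)(C)[C@H](O)C2 | target

## Step count and least certain steps

Total: 9 steps. Longest linear sequence: 9 steps from 1; the route is fully linear, and reagent 4 is generated within step 2.

**Step 6 (key step).** The most likely failure is loss of chemoselectivity: oxidation of the prenyl alkene by the oxo-manganese species or its ene-type chlorination by hypochlorous acid at partial conversion. Opening of the oxirane on acidic supports, assisted by the peri ester carbonyl, is a second concern. The product should therefore be passed only through triethylamine-deactivated silica or carried on crude, and the sense of induction should be confirmed at 12 before material is committed. The fallback changes the order of events so that the oxidant never meets a second alkene. It sets out from 1 and comes back at 11. Compound 1 is annulated with 7 under the conditions of step 4 to give methyl 8-bromo-7-hydroxy-2,2-dimethyl-2H-chromene-5-carboxylate F1. Acylation as in step 5 gives methyl 8-bromo-7-[(2,2-dimethylpropanoyl)oxy]-2,2-dimethyl-2H-chromene-5-carboxylate F2. The same Mn(salen) oxidation gives methyl (1aR,7bR)-4-bromo-5-[(2,2-dimethylpropanoyl)oxy]-2,2-dimethyl-1a,7b-dihydro-2H-oxireno[2,3-c]chromene-7-carboxylate F3. Negishi coupling of F3 with 4 under the neutral, room-temperature conditions of step 2 then introduces the prenyl group and gives 11.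

**Step 4.** C-alkylation at a carbon ortho to the ester may be sluggish, and a second annulation on the remaining phenol may compete, so that conversion and mono-selectivity cannot both be high. The fallback replaces the condensation by a sigmatropic sequence. It sets out from 6 and comes back at 9. Copper-catalysed mono-O-alkylation of 6 with 3-chloro-3-methylbut-1-yne (CuCl2 cat., DBU, MeCN, 0 °C) gives methyl 3-hydroxy-4-(3-methylbut-2-en-1-yl)-5-[(2-methylbut-3-yn-2-yl)oxy]benzoate F4. Heating F4 (N,N-diethylaniline, about 150 °C) triggers aryl propargyl ether Claisen rearrangement, 1,5-hydrogen shift and oxa-6π closure. The rearrangement can only end at the free ortho carbon, because the other one carries the prenyl group, and this gives 9.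

**Step 9.** Proton transfer from the free phenol and carbinol to the phosphonate carbanion, and the reduced electrophilicity of the phenoxide aldehyde, may leave the olefination incomplete. The fallback masks the phenol. It sets out from 13 and comes back at 15. Phenol-selective silylation (TBSCl, imidazole, DMF, 0 °C; the C3 carbinol next to the quaternary carbon is much slower) gives (3R)-7-[(tert-butyldimethylsilyl)oxy]-3-hydroxy-2,2-dimethyl-8-(3-methylbut-2-en-1-yl)-3,4-dihydro-2H-chromene-5-carbaldehyde F5. Olefination with 14 (NaH, 15-crown-5, THF) gives (3R)-7-[(tert-butyldimethylsilyl)oxy]-2,2-dimethyl-8-(3-methylbut-2-en-1-yl)-5-[(E)-2-phenylethenyl]-3,4-dihydro-2H-chromen-3-ol F6. Fluoride (TBAF, THF, 0 °C) then releases 15.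

**Step 7.** Aluminium-assisted ionisation of the oxirane at C4 followed by a 1,2-hydride shift (Meinwald rearrangement) would pass through a C3 ketone and erode the enantiomeric purity on reduction. Hydride attack at C3 is the lesser risk. The fallback separates the epoxide opening from the ester reductions and makes it a radical process. It sets out from 11 and comes back at 12. Treatment of 11 with Cp2TiCl (from Cp2TiCl2 and Zn) and 1,4-cyclohexadiene in THF cleaves the benzylic C4–O bond homolytically and transfers a hydrogen atom to C4, giving methyl (3R)-7-[(2,2-dimethylpropanoyl)oxy]-3-hydroxy-2,2-dimethyl-8-(3-methylbut-2-en-1-yl)-3,4-dihydro-2H-chromene-5-carboxylate F7. LiAlH4 then reduces both esters of F7 to give 12.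

**Step 8.** Oxidative degradation of the electron-rich free phenol on the manganese oxide, and strong adsorption of the polar triol, may lower the recovery. The fallback keeps the phenol masked during the oxidation. It sets out from 12 and comes back at 13. Phenolate-selective acetylation (Ac2O, aq NaOH, 0 °C) gives (3R)-3-hydroxy-5-(hydroxymethyl)-2,2-dimethyl-8-(3-methylbut-2-en-1-yl)-3,4-dihydro-2H-chromen-7-yl acetate F8. MnO2 oxidation gives (3R)-5-formyl-3-hydroxy-2,2-dimethyl-8-(3-methylbut-2-en-1-yl)-3,4-dihydro-2H-chromen-7-yl acetate F9. Methanolysis (K2CO3, MeOH, 0 °C) returns 13.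

## Further compounds

F1 | step 6 | methyl 8-bromo-7-hydroxy-2,2-dimethyl-2H-chromene-5-carboxylate | Brc1c(O)cc(C(=O)OC)c2c1OC(C)(C)C=C2
F2 | step 6 | methyl 8-bromo-7-[(2,2-dimethylpropanoyl)oxy]-2,2-dimethyl-2H-chromene-5-carboxylate | Brc1c(OC(=O)C(C)(C)C)cc(C(=O)OC)c2c1OC(C)(C)C=C2
F3 | step 6 | methyl (1aR,7bR)-4-bromo-5-[(2,2-dimethylpropanoyl)oxy]-2,2-dimethyl-1a,7b-dihydro-2H-oxireno[2,3-c]chromene-7-carboxylate | Brc1c(OC(=O)C(C)(C)C)cc(C(=O)OC)c2c1OC(C)(C)[C@@H]1O[C@@H]12
F4 | step 4 | methyl 3-hydroxy-4-(3-methylbut-2-en-1-yl)-5-[(2-methylbut-3-yn-2-yl)oxy]benzoate | COC(=O)c1cc(O)c(CC=C(C)C)c(OC(C)(C)C#C)c1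
F5 | step 9 | (3R)-7-[(tert-butyldimethylsilyl)oxy]-3-hydroxy-2,2-dimethyl-8-(3-methylbut-2-en-1-yl)-3,4-dihydro-2H-chromene-5-carbaldehyde | CC(C)=CCc1c(O[Si](C)(C)C(C)(C)C)cc(C=O)c2c1OC(C)(C)[C@H](O)C2
F6 | step 9 | (3R)-7-[(tert-butyldimethylsilyl)oxy]-2,2-dimethyl-8-(3-methylbut-2-en-1-yl)-5-[(E)-2-phenylethenyl]-3,4-dihydro-2H-chromen-3-ol | CC(C)=CCc1c(O[Si](C)(C)C(C)(C)C)cc(/C=C/c2ccccc2)c2c1OC(C)(C)[C@H](O)C2
F7 | step 7 | methyl (3R)-7-[(2,2-dimethylpropanoyl)oxy]-3-hydroxy-2,2-dimethyl-8-(3-methylbut-2-en-1-yl)-3,4-dihydro-2H-chromene-5-carboxylate | CC(C)=CCc1c(OC(=O)C(C)(C)C)cc(C(=O)OC)c2c1OC(C)(C)[C@H](O)C2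
F8 | step 8 | (3R)-3-hydroxy-5-(hydroxymethyl)-2,2-dimethyl-8-(3-methylbut-2-en-1-yl)-3,4-dihydro-2H-chromen-7-yl acetate | CC(C)=CCc1c(OC(C)=O)cc(CO)c2c1OC(C)(C)[C@H](O)C2
F9 | step 8 | (3R)-5-formyl-3-hydroxy-2,2-dimethyl-8-(3-methylbut-2-en-1-yl)-3,4-dihydro-2H-chromen-7-yl acetate | CC(C)=CCc1c(OC(C)=O)cc(C=O)c2c1OC(C)(C)[C@H](O)C2
A1 | alternative 1 | 3-[(E)-2-phenylethenyl]cyclobut-2-en-1-one | O=C1C=C(/C=C/c2ccccc2)C1
A2 | alternative 1 | triisopropyl[(5-methylhex-4-en-1-yn-1-yl)oxy]silane | CC(C)=CCC#CO[Si](C(C)C)(C(C)C)C(C)C
A3 | alternative 1 | 2-(3-methylbut-2-en-1-yl)-5-[(E)-2-phenylethenyl]-3-[(triisopropylsilyl)oxy]phenol | CC(C)=CCc1c(O)cc(/C=C/c2ccccc2)cc1O[Si](C(C)C)(C(C)C)C(C)C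
A4 | alternative 2 | 1-methoxy-2-(3-methylbut-2-en-1-yl)-1,3-bis[(trimethylsilyl)oxy]buta-1,3-diene | COC(O[Si](C)(C)C)=C(CC=C(C)C)C(=C)O[Si](C)(C)C
A5 | alternative 2 | (7E)-2-methyl-8-phenylocta-2,7-dien-5-yn-4-one | CC(C)=CC(=O)C#C/C=C/c1ccccc1
A6 | alternative 2 | 7-hydroxy-2,2-dimethyl-8-(3-methylbut-2-en-1-yl)-5-[(E)-2-phenylethenyl]-2,3-dihydro-4H-chromen-4-one | CC(C)=CCc1c(O)cc(/C=C/c2ccccc2)c2c1OC(C)(C)CC2=O
A7 | alternative 3 | (2R)-2-(2-{[5-iodo-3-(methoxymethoxy)-2-(3-methylbut-2-en-1-yl)phenyl]oxy}propan-2-yl)oxirane | CC(C)=CCc1c(OCOC)cc(I)cc1OC(C)(C)[C@H]1CO1
A8 | alternative 3 | norbornene (bicyclo[2.2.1]hept-2-ene) | C1=CC2CCC1C2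
A9 | alternative 3 | styrene | C=Cc1ccccc1
A10 | alternative 3 | (3R)-7-(methoxymethoxy)-2,2-dimethyl-8-(3-methylbut-2-en-1-yl)-5-[(E)-2-phenylethenyl]-3,4-dihydro-2H-chromen-3-ol | CC(C)=CCc1c(OCOC)cc(/C=C/c2ccccc2)c2c1OC(C)(C)[C@H](O)C2
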